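**Retrosynthetic overview**
1. 11 ⇒ 7 + 8: the C4–C4a bond and the lactone C(=O)–O bond are cut together. Forward, a chiral carbene turns cinnamaldehyde into its Breslow (acyl-anion/homoenolate-equivalent) intermediate, and an oxidative [3+3] annulation sets C4 in the last step.
2. 7 ⇒ 4 + 2 × 5: both prenyl C–C bonds at one ring carbon (alkylative dearomatisation).
3. 4 ⇒ 1 + 2: aryl–acyl bond (Friedel–Crafts); the side-chain stereocentre is bought.
4. Ring order: the carbocycle is the purchased phloroglucinol ring, dearomatised in step 2; the dihydropyranone ring is the only ring built, and it is built last.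

Assumption: (2R)-2-methylbutanoic acid is bought enantiopure, and the enolised triketones are drawn in the tautomer that matches the target SMILES.

**Step 1**
Reactants: 1 (2R)-2-methylbutanoic acid; 2 phloroglucinol
Product: 4 (2R)-2-methyl-1-(2,4,6-trihydroxyphenyl)butan-1-one, via acid chloride 3 (not isolated)
Conditions: (COCl)2 (1.1 equiv), cat. DMF, CH2Cl2, 0 °C → rt; then 2, AlCl3 (3.5 equiv), PhNO2/CH2Cl2, 0 °C → rt; aq. HCl work-up
Reagents that add atoms: phloroglucinol (2), Oc1cc(O)cc(O)c1
Why: Friedel–Crafts C-acylation of the very electron-rich, threefold-symmetric phloroglucinol stops at the chelated mono-ketone, and the acid chloride is made and used at or below room temperature so the purchased (R)-α-centre is not enolised (no new stereocentre is formed).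

**Step 2**
Reactants: 4 (2R)-2-methyl-1-(2,4,6-trihydroxyphenyl)butan-1-one; 5 prenyl bromide (1-bromo-3-methylbut-2-ene)
Product: 7 3,5-dihydroxy-2-[(2R)-2-methylbutanoyl]-6,6-bis(3-methylbut-2-en-1-yl)cyclohexa-2,4-dien-1-one, via mono-prenyl ketone 6 (not isolated)
Conditions: NaOMe (3 equiv), MeOH, 0 °C; 5 (2.1 equiv) added slowly, 0 °C → rt; 1 M HCl; chromatography
Reagents that add atoms: prenyl bromide (5), CC(C)=CCBr
Why: Alkylative dearomatisation (lupulone-type C-prenylation): in methanol the solvated phenoxide is alkylated at carbon, first to 6 and then again at the same prenyl-bearing carbon to give the gem-diprenyl vinylogous acid 7, which is separated from the aromatic 3,5-diprenyl isomer and the triprenyl by-product; no stereocentre is formed and the side-chain α-hydrogen is not acidic in the delocalised anion.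

**Step 3**
Reactants: 7 3,5-dihydroxy-2-[(2R)-2-methylbutanoyl]-6,6-bis(3-methylbut-2-en-1-yl)cyclohexa-2,4-dien-1-one; 8 (E)-cinnamaldehyde
Product: 11 (4S)-5-hydroxy-6-[(2R)-2-methylbutanoyl]-8,8-bis(3-methylbut-2-en-1-yl)-4-phenyl-3,4-dihydro-2H-chromene-2,7(8H)-dione, via Breslow intermediate 9 (not isolated), via cinnamoyl azolium 10 (not isolated)
Conditions: (5aS,10bR)-2-mesityl-5a,10b-dihydro-4H,6H-indeno[2,1-b][1,2,4]triazolo[4,3-d][1,4]oxazin-2-ium chloride (10 mol%), 3,3',5,5'-tetra-tert-butyldiphenoquinone (1.2 equiv), iPr2NEt (1.5 equiv), 4 Å MS, toluene, rt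
Reagents that add atoms: (E)-cinnamaldehyde (8), O=C/C=C/c1ccccc1
Why: Oxidative NHC-catalysed [3+3] annulation (Michael addition–lactonisation): the carbene adds to the aldehyde carbon of 8 to give the Breslow intermediate 9, which the diphenoquinone oxidises to the (E)-cinnamoyl azolium 10; the only C–H ring carbon of 7 (C-4 of the dienone) then adds to Cβ on the Si face left open by the indane wall of the catalyst, setting C-4 of the chromenedione as S, and the non-chelated enol oxygen next to the gem-diprenyl carbon takes the acyl group, giving the lactone that keeps the chelated β-triketone and releasing the carbene.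

**Compound list**
1 | (2R)-2-methylbutanoic acid | CC[C@@H](C)C(=O)O | starting material
2 | phloroglucinol (benzene-1,3,5-triol) | Oc1cc(O)cc(O)c1 | starting material
3 | (2R)-2-methylbutanoyl chloride | CC[C@@H](C)C(=O)Cl | intermediate (not isolated)
4 | (2R)-2-methyl-1-(2,4,6-trihydroxyphenyl)butan-1-one | CC[C@@H](C)C(=O)c1c(O)cc(O)cc1O | intermediate
5 | prenyl bromide (1-bromo-3-methylbut-2-ene) | CC(C)=CCBr | starting material
6 | (2R)-2-methyl-1-[2,4,6-trihydroxy-3-(3-methylbut-2-en-1-yl)phenyl]butan-1-one | CC[C@@H](C)C(=O)c1c(O)cc(O)c(CC=C(C)C)c1O | intermediate (not isolated)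
7 | 3,5-dihydroxy-2-[(2R)-2-methylbutanoyl]-6,6-bis(3-methylbut-2-en-1-yl)cyclohexa-2,4-dien-1-one | CC[C@@H](C)C(=O)C1=C(O)C=C(O)C(CC=C(C)C)(CC=C(C)C)C1=O | intermediate
8 | (E)-cinnamaldehyde | O=C/C=C/c1ccccc1 | starting material
9 | Breslow intermediate (enaminol from the carbene of the (5aS,10bR) catalyst and 8; enaminol C=C geometry not specified) | Cc1cc(C)c(N2N=C3CO[C@H]4Cc5ccccc5[C@H]4N3C2=C(O)/C=C/c2ccccc2)c(C)c1 | intermediate (not isolated)
10 | (E)-cinnamoyl azolium of the (5aS,10bR) catalyst, written as its chloride | Cc1cc(C)c(-[n+]2nc3CO[C@H]4Cc5ccccc5[C@H]4n3c2C(=O)/C=C/c2ccccc2)c(C)c1.[Cl-] | intermediate (not isolated)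
11 | (4S)-5-hydroxy-6-[(2R)-2-methylbutanoyl]-8,8-bis(3-methylbut-2-en-1-yl)-4-phenyl-3,4-dihydro-2H-chromene-2,7(8H)-dione | CC[C@@H](C)C(=O)C1=C(O)C2=C(OC(=O)C[C@H]2c2ccccc2)C(CC=C(C)C)(CC=C(C)C)C1=O | target

**Totals**
Total step count: 3. Longest linear sequence: 3 steps (1 and 2 → 4 → 7 → 11).

**Steps most likely to fail, with fallbacks**

Step 3 is the riskiest. Three things can go wrong:
- the acidic triketone may suppress carbene formation;
- the lactone may close on the other enol oxygen;
- the facial sense rests on a steric model of the s-cis acyl azolium that I could not confirm against a reported example, so it must be checked on the first run. The two C-4 epimers are diastereomers here, and the (5aR,10bS) antipode of the precatalyst is the direct correction.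

The fallback sets out from 7 (with 8) and comes back at 11. It uses iminium catalysis instead of carbene catalysis. With (S)-α,α-diphenylprolinol trimethylsilyl ether (20 mol%) in CH2Cl2 at room temperature, the enol carbon of 7 adds to the Si face of the cinnamaldehyde iminium ion. The aldehyde is then trapped reversibly by the neighbouring enol hydroxyl as the lactol (4S)-2,5-dihydroxy-6-[(2R)-2-methylbutanoyl]-8,8-bis(3-methylbut-2-en-1-yl)-4-phenyl-3,4-dihydro-2H-chromen-7(8H)-one F1, a mixture of anomers. Oxidation of the lactol with catalytic TPAP and N-methylmorpholine N-oxide gives 11.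

Step 2 is next. The second prenyl group can also go to the free ring carbon, giving the aromatic 3,5-diprenyl isomer, and a third can add, so the yield of 7 is expected to be modest (roughly 20–35%). The fallback sets out from 4 and comes back at 11 by reversing the order of events. The step-3 catalyst system is applied to 4, where the free para-hydroxyl should close the lactone, to give (4S)-5,7-dihydroxy-6-[(2R)-2-methylbutanoyl]-4-phenyl-3,4-dihydro-2H-chromen-2-one F2. C-8 is then the only unsubstituted ring carbon, and it is prenylated twice with prenyl bromide and DBU in THF (a non-nucleophilic base, so the lactone stays closed) to give 11; no 3,5-diprenyl arene can form.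

Step 1 is the least risky. The concern is partial racemisation of the α-branched acyl chloride under AlCl3 through a ketene, or over-acylation. The fallback sets out from 1 and comes back at 4. Acid 1 is activated as its mixed anhydride with trifluoroacetic anhydride (CH2Cl2, 0 °C, no aluminium) and acylates 1,3,5-trimethoxybenzene to give (2R)-2-methyl-1-(2,4,6-trimethoxyphenyl)butan-1-one F3. BBr3 (CH2Cl2, −78 °C → rt) then cleaves the three methyl ethers to give 4.

**Further compounds**
F1 | step 3 | (4S)-2,5-dihydroxy-6-[(2R)-2-methylbutanoyl]-8,8-bis(3-methylbut-2-en-1-yl)-4-phenyl-3,4-dihydro-2H-chromen-7(8H)-one (anomeric mixture) | CC[C@@H](C)C(=O)C1=C(O)C2=C(OC(O)C[C@H]2c2ccccc2)C(CC=C(C)C)(CC=C(C)C)C1=O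
F2 | step 2 | (4S)-5,7-dihydroxy-6-[(2R)-2-methylbutanoyl]-4-phenyl-3,4-dihydro-2H-chromen-2-one | CC[C@@H](C)C(=O)c1c(O)c2[C@H](c3ccccc3)CC(=O)Oc2cc1O
F3 | step 1 | (2R)-2-methyl-1-(2,4,6-trimethoxyphenyl)butan-1-one | CC[C@@H](C)C(=O)c1c(OC)cc(OC)cc1OC
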